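**Plan**
- Retrosynthetic cuts, in order: the 1′,5′-epoxide and C1′–C2′ of the epoxide half (xanthane numbering, primes for that half); C11=C13 and the C8–O/C12 lactone of the hydroxy half; C3–C11′ (spiro cyclohexene); C1–C2; then C9–C10 together with C1–O(C7) in one cascade; last C11′–C13′ between the halves.
- Feature used: the cycloheptane of the hydroxy half (C1, C5–C10) carries oxygen at C1, the methyl stereocentre C10 beside it and the lactone carbons C7/C8 across the ring, so a 2-methylcyclohept-4-enone (C1=O, C10–CH3, C7=C8) is hidden in it.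
- Forward: ring B cycloheptene by ring-closing metathesis and its cis-lactone by iodolactonisation; chain joined at C11′ by enolate alkylation; hydroxy-half cycloheptenone by alkynol cycloisomerisation/Claisen shift; cyclohexene by palladium enolate alkenylation; ring A lactone; side chain, methylene, epoxide.
- Stereochemistry: (R)-but-3-yn-2-ol sets C7′ through a Johnson–Claisen shift and hence C8′; crotylboration sets C10′; two Sharpless epoxidations set C5 (after an inverting alkynylalane opening) and C7; C7 is relayed to C10 in the key step; C1, C11′, C7/C8 and the epoxide follow from the ring systems.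

Key step: step 23

Remark: atoms are numbered as in xanthanolides (C1–C15, primes for the epoxide half); TBS = tert-butyldimethylsilyl, PMB = 4-methoxybenzyl, Ipc = isopinocampheyl; 2-(PMB-oxy)acetaldehyde, both but-3-yn-2-ol enantiomers and 1-propynyllithium are taken as purchasable.

**Ring B lactone**

Step 1
Reactants: 1 (R)-but-3-yn-2-ol; 2 2-(2-bromoethyl)-1,3-dioxolane
Product: 3 (2R)-6-(1,3-dioxolan-2-yl)hex-3-yn-2-ol
Conditions: n-BuLi (2.1 equiv), THF, −78 °C; then 2, DMPU, −78 °C → rt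
Reagents that add atoms: none
Why: Acetylide alkylation: the dilithiated propargylic alcohol should react at carbon with the primary bromide and leave the carbinol centre untouched.

Step 2
Reactants: 3 (2R)-6-(1,3-dioxolan-2-yl)hex-3-yn-2-ol
Product: 4 (2R,3E)-6-(1,3-dioxolan-2-yl)hex-3-en-2-ol
Conditions: NaAlH2(OCH2CH2OMe)2, THF, 0 °C → rt
Reagents that add atoms: none
Why: Hydroxyl-directed trans-hydroalumination of a propargylic alcohol should give the E allylic alcohol only.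

Step 3
Reactants: 4 (2R,3E)-6-(1,3-dioxolan-2-yl)hex-3-en-2-ol
Product: 6 ethyl (3R,4E)-3-(3-oxopropyl)hex-4-enoate, via dioxolane ester 5 (not isolated)
Conditions: MeC(OEt)3, EtCO2H (cat.), 140 °C; concentrate; then 1 M HCl, THF, rt
Reagents that add atoms: triethyl orthoacetate, CCOC(C)(OCC)OCC; water, O
Why: Johnson–Claisen rearrangement through a chair with the carbinol methyl equatorial should transfer the (R)-carbinol chirality to C7′ (R) and leave an E propenyl group, after which acid hydrolyses the acetal.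

Step 4
Reactants: 6 ethyl (3R,4E)-3-(3-oxopropyl)hex-4-enoate
Product: 7 ethyl (3R,6R,7S)-6-hydroxy-7-methyl-3-[(E)-prop-1-enyl]non-8-enoate
Conditions: (E)-crotyl-B(Ipc)2 [from trans-but-2-ene, KOt-Bu, n-BuLi, (−)-Ipc2BOMe, BF3·OEt2], THF, −78 °C; then NaBO3·4H2O
Reagents that add atoms: (E)-crotyldiisopinocampheylborane, C/C=C/CB(C1CC2CC(C1C)C2(C)C)C1CC2CC(C1C)C2(C)C
Why: Brown crotylboration through a closed chair: the Ipc groups should direct attack to the aldehyde Si face and the E crotyl unit gives the anti adduct, which sets C10′ (S); the C1′ carbinol is oxidised later.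

Step 5
Reactants: 7 ethyl (3R,6R,7S)-6-hydroxy-7-methyl-3-[(E)-prop-1-enyl]non-8-enoate
Product: 8 ethyl [(1R,4S,5R)-5-hydroxy-4-methylcyclohept-2-en-1-yl]acetate
Conditions: second-generation Grubbs catalyst (5 mol%), CH2Cl2 (5 mM), 40 °C
Reagents that add atoms: none
Why: Ring-closing metathesis of the vinyl and propenyl groups should close the cycloheptene (C8′=C9′) with loss of propene.

Step 6
Reactants: 8 ethyl [(1R,4S,5R)-5-hydroxy-4-methylcyclohept-2-en-1-yl]acetate
Product: 10 (3aR,6R,7R,8S,8aS)-6-hydroxy-8-iodo-7-methyloctahydro-2H-cyclohepta[b]furan-2-one, via carboxylic acid 9 (not isolated)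
Conditions: LiOH, THF–H2O, rt; then NaHCO3, I2, 0 °C, dark
Reagents that add atoms: iodine, II; LiOH, [Li+].[OH-]
Why: Saponification then 5-exo iodolactonisation: the carboxylate can reach C8′ only on the face of its own tether, so the lactone is cis-fused (C8′ set by C7′) with iodine anti at C9′.

Step 7
Reactants: 10 (3aR,6R,7R,8S,8aS)-6-hydroxy-8-iodo-7-methyloctahydro-2H-cyclohepta[b]furan-2-one
Product: 11 (3aR,6R,7S,8aR)-6-hydroxy-7-methyloctahydro-2H-cyclohepta[b]furan-2-one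
Conditions: Bu3SnH, AIBN (cat.), benzene, 80 °C
Reagents that add atoms: none
Why: Radical chain dehalogenation removes the iodine without touching a stereocentre.

Step 8
Reactants: 11 (3aR,6R,7S,8aR)-6-hydroxy-7-methyloctahydro-2H-cyclohepta[b]furan-2-one
Product: 12 (3aR,7S,8aR)-7-methylhexahydro-2H-cyclohepta[b]furan-2,6(3H)-dione
Conditions: Dess–Martin periodinane, NaHCO3, CH2Cl2, rt
Reagents that add atoms: none
Why: Buffered Dess–Martin oxidation should give the C1′ ketone without epimerising C10′.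

Step 9
Reactants: 12 (3aR,7S,8aR)-7-methylhexahydro-2H-cyclohepta[b]furan-2,6(3H)-dione
Product: 13 ring B lactone: 6,6-ethylenedioxy ketal of 12 (3aR,7S,8aR)
Conditions: Me3SiOCH2CH2OSiMe3, Me3SiOTf (cat.), CH2Cl2, −78 → −20 °C
Reagents that add atoms: 1,2-bis(trimethylsilyloxy)ethane, C[Si](C)(C)OCCO[Si](C)(C)C
Why: Noyori ketalisation under aprotic conditions should protect the ketone without enolising toward C10′.

**Hydroxy-half side chain**

Step 10
Reactants: 14 triethyl phosphonoacetate; 15 (2-bromoethoxy)(tert-butyl)dimethylsilane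
Product: 16 ethyl 4-(TBS-oxy)-2-(diethoxyphosphoryl)butanoate (racemic)
Conditions: NaH, DMF, 0 °C; then 15, NaI (cat.), 60 °C
Reagents that add atoms: none
Why: C-alkylation of the phosphonoacetate anion with a primary bromide installs the C11–C12 arm.

Step 11
Reactants: 16 ethyl 4-(TBS-oxy)-2-(diethoxyphosphoryl)butanoate; 17 2-(PMB-oxy)acetaldehyde
Product: 18 ethyl (2E)-2-[2-(TBS-oxy)ethyl]-4-(PMB-oxy)but-2-enoate
Conditions: NaH, THF, 0 °C; then 17, 0 °C → rt
Reagents that add atoms: none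
Why: Horner–Wadsworth–Emmons olefination of an α-alkyl phosphonoacetate should give the E enoate, with C9 cis to the C11 arm.

Step 12
Reactants: 18 ethyl (2E)-2-[2-(TBS-oxy)ethyl]-4-(PMB-oxy)but-2-enoate
Product: 19 (2E)-2-[2-(TBS-oxy)ethyl]-4-(PMB-oxy)but-2-en-1-ol
Conditions: i-Bu2AlH, CH2Cl2, −78 °C
Reagents that add atoms: none
Why: 1,2-Reduction of the enoate gives the allylic alcohol with the alkene geometry kept.

Step 13
Reactants: 19 (2E)-2-[2-(TBS-oxy)ethyl]-4-(PMB-oxy)but-2-en-1-ol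
Product: 20 (2E)-1-bromo-2-[2-(TBS-oxy)ethyl]-4-(PMB-oxy)but-2-ene
Conditions: CBr4, PPh3, CH2Cl2, 0 °C
Reagents that add atoms: carbon tetrabromide, BrC(Br)(Br)Br
Why: Appel bromination converts the primary allylic alcohol into the bromide without allylic transposition.

Step 14
Reactants: 20 (2E)-1-bromo-2-[2-(TBS-oxy)ethyl]-4-(PMB-oxy)but-2-ene; 21 prop-2-yn-1-ol
Product: 22 (5Z)-5-[2-(TBS-oxy)ethyl]-7-(PMB-oxy)hept-5-en-2-yn-1-ol
Conditions: CuI (10 mol%), K2CO3, NaI (cat.), DMF, rt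
Reagents that add atoms: none
Why: Copper-catalysed coupling of a terminal alkyne with a primary allylic bromide should give the skipped enyne at the CH2 terminus (C6).

Step 15
Reactants: 22 (5Z)-5-[2-(TBS-oxy)ethyl]-7-(PMB-oxy)hept-5-en-2-yn-1-ol
Product: 23 (2E,5Z)-5-[2-(TBS-oxy)ethyl]-7-(PMB-oxy)hepta-2,5-dien-1-ol
Conditions: NaAlH2(OCH2CH2OMe)2, THF, 0 °C → rt
Reagents that add atoms: none
Why: trans-Hydroalumination of the propargylic alcohol gives the E allylic alcohol; the isolated trisubstituted alkene is inert.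

Step 16
Reactants: 23 (2E,5Z)-5-[2-(TBS-oxy)ethyl]-7-(PMB-oxy)hepta-2,5-dien-1-ol
Product: 24 [(2R,3R)-3-{(2E)-2-[2-(TBS-oxy)ethyl]-4-(PMB-oxy)but-2-enyl}oxiran-2-yl]methanol
Conditions: Ti(Oi-Pr)4 (cat.), D-(−)-diethyl tartrate (cat.), t-BuOOH, 4 Å MS, CH2Cl2, −20 °C
Reagents that add atoms: tert-butyl hydroperoxide, CC(C)(C)OO
Why: Sharpless asymmetric epoxidation: the D-tartrate catalyst should give the (2R,3R)-epoxy alcohol by reagent control, and only the free allylic alcohol is epoxidised.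

Step 17
Reactants: 24 [(2R,3R)-3-{(2E)-2-[2-(TBS-oxy)ethyl]-4-(PMB-oxy)but-2-enyl}oxiran-2-yl]methanol
Product: 25 (2S,3R,5Z)-5-[2-(TBS-oxy)ethyl]-7-(PMB-oxy)-3-(prop-1-ynyl)hept-5-ene-1,2-diol
Conditions: Et2AlC≡CMe (from 1-propynyllithium and Et2AlCl), toluene, 0 °C → rt
Reagents that add atoms: diethyl(prop-1-ynyl)aluminium, CC[Al](CC)C#CC
Why: Alkynylalane opening of a 2,3-epoxy alcohol takes place at C3 with inversion, which sets C5 (R) and brings in the methyl-capped alkyne.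

Step 18
Reactants: 25 (2S,3R,5Z)-5-[2-(TBS-oxy)ethyl]-7-(PMB-oxy)-3-(prop-1-ynyl)hept-5-ene-1,2-diol
Product: 27 (2R,4Z)-4-[2-(TBS-oxy)ethyl]-6-(PMB-oxy)-2-(prop-1-ynyl)hex-4-en-1-ol, via aldehyde 26 (not isolated)
Conditions: NaIO4, THF–H2O, 0 °C; then NaBH4, MeOH, 0 °C
Reagents that add atoms: none
Why: Periodate glycol cleavage followed at once by borohydride reduction excises the extra carbon and gives C13′–OH before the α-alkynyl aldehyde can epimerise.

**Union and key step**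

Step 19
Reactants: 27 (2R,4Z)-4-[2-(TBS-oxy)ethyl]-6-(PMB-oxy)-2-(prop-1-ynyl)hex-4-en-1-ol; 13 ring B lactone
Product: 29 alkylated lactone: 13 bearing at C11′ (anti to C6′) the side chain of 27 through C13′, via triflate 28 (not isolated)
Conditions: 27, n-BuLi then Tf2O, Et2O, −78 °C; cannulated into the Li enolate of 13 [LiN(i-Pr)2, THF, −78 °C], DMPU, −78 → −40 °C
Reagents that add atoms: none
Why: SN2 alkylation of the lactone enolate by a primary triflate (chosen over the iodide to outrun elimination at the β-branched centre) forms C11′–C13′ on the convex face; the C11′ configuration is transient because the centre is enolised again in step 28.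

Step 20
Reactants: 29 alkylated lactone
Product: 30 allylic alcohol: 29 with C9–OH free
Conditions: DDQ, CH2Cl2–pH 7 buffer, 0 °C
Reagents that add atoms: none
Why: Oxidative cleavage of the PMB ether frees the allylic alcohol while the silyl ether, ketal and alkyne stay.

Step 21
Reactants: 30 allylic alcohol
Product: 31 epoxy alcohol: (7R,8S)-7,8-epoxide of 30
Conditions: Ti(Oi-Pr)4 (cat.), L-(+)-diethyl tartrate (cat.), t-BuOOH, 4 Å MS, CH2Cl2, −20 °C
Reagents that add atoms: tert-butyl hydroperoxide, CC(C)(C)OO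
Why: Sharpless asymmetric epoxidation of the trisubstituted allylic alcohol: the L-tartrate catalyst should set C7 (R) by reagent control, independent of the remote centres.

Step 22
Reactants: 31 epoxy alcohol
Product: 33 key-step precursor: C7 (R) tertiary vinyl carbinol with C5 (R) propynyl and C12–OTBS, via epoxy iodide 32 (not isolated)
Conditions: PPh3, I2, imidazole, THF, 0 °C; then Zn dust, AcOH, rt
Reagents that add atoms: none
Why: Appel-type iodination followed by zinc-induced reductive opening of the 2,3-epoxy iodide gives the C8=C9 vinyl group and the C7 tertiary alcohol with the C7–O bond, and so its configuration, kept.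

Step 23
Reactants: 33 key-step precursor
Product: 35 cis-2,7-disubstituted cyclohept-4-enone (C1 ketone; C10 S methyl; C5 R branch to the lactone; C7=C8 bearing the TBS-oxyethyl arm), via enol ether 34 (not isolated)
Conditions: Ph3PAuNTf2 (5 mol%), 4 Å MS, toluene, rt; then 110 °C
Reagents that add atoms: none
Why: The cationic monovalent gold complex activates the C1≡C10 triple bond and the C7 hydroxyl adds anti in a 5-exo-dig closure, so that protodeauration leaves the Z enol ether (C14 methyl cis to the ring oxygen) of a 2-ethylidene-5-vinyltetrahydrofuran. On heating, the array C10=C1–O–C7–C8=C9 undergoes a Claisen [3,3] shift through the geometry that the five-membered ring imposes; C9–C10 forms, C7–O breaks, and the ring is enlarged to the seven-membered C1 ketone with the C7=C8 alkene (carbocycle closed by ring expansion). The closest known reaction type is the tandem 5-exo-dig cyclisation/Claisen rearrangement of 4-alkyn-1-ols that carry a vinyl group on the carbinol carbon, which gives cyclohept-4-enones. C10 is the only new stereocentre: the vinyl group can reach C10 only on the tetrahydrofuran face on which it stands, which is the face opposite the C13′ branch at C5 (fixed by steps 17 and 21), and with the Z enol ether this places the methyl cis to that branch (C10 S). The step needs exo rather than endo attack, secured by the γ-hydroxy alkyne geometry, and survival of the exocyclic enol ether until it rearranges, for which dry, acid-free conditions are chosen; lactone, ketal and silyl ether are spectators.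

**Cyclohexene and ring A lactone**

Step 24
Reactants: 1 (R)-but-3-yn-2-ol
Product: 36 (R)-(but-3-yn-2-yloxy)(tert-butyl)dimethylsilane
Conditions: t-BuMe2SiCl, imidazole, CH2Cl2, rt
Reagents that add atoms: tert-butyldimethylsilyl chloride, CC(C)(C)[Si](C)(C)Cl
Why: Standard silylation of a secondary alcohol; this carbinol becomes C4 (and C4′) and is oxidised at the end.

Step 25
Reactants: 35 cyclohept-4-enone; 36 (R)-(but-3-yn-2-yloxy)(tert-butyl)dimethylsilane
Product: 37 C1 (S) tertiary propargylic alcohol (C2≡C3–C4 unit trans to the C10 methyl and the C5 branch)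
Conditions: 36, n-BuLi, THF, −78 °C; anhydrous CeCl3, −78 °C; then 35, −78 °C
Reagents that add atoms: none
Why: 1,2-Addition of a weakly basic cerium acetylide, which should not enolise the ketone or touch the lactone; C2 is expected to enter on the β face (equatorial), because the axial path crosses the ring under the C6/C9 hydrogens and the C7=C8 bond, leaving the hydroxyl axial and cis to both α substituents.

Step 26
Reactants: 37 C1 (S) tertiary propargylic alcohol
Product: 39 2,5-dihydro-1,2-oxasilole (O–SiMe2 bridge from C1–O to C3; H on C2), via silyl ether 38 (not isolated)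
Conditions: (HMe2Si)2NH, neat, 60 °C, then evaporation; [Cp*Ru(MeCN)3]PF6 (5 mol%), CH2Cl2, 0 °C → rt
Reagents that add atoms: 1,1,3,3-tetramethyldisilazane, C[SiH](C)N[SiH](C)C
Why: Silylation followed by ruthenium-catalysed intramolecular endo-dig trans-hydrosilylation places silicon on C3 and hydrogen on C2 trans to it, and masks the C1 hydroxyl for the next step.

Step 27
Reactants: 39 2,5-dihydro-1,2-oxasilole
Product: 40 (Z)-vinyl iodide (C3–I cis to C1; free C1–OH)
Conditions: N-iodosuccinimide, 2,6-lutidine, (CF3)2CHOH–CH2Cl2, −20 °C; then aq. NaHCO3, MeOH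
Reagents that add atoms: N-iodosuccinimide, O=C1CCC(=O)N1I
Why: ipso-Iododesilylation of the alkenylsilane proceeds with retention; the masked C1 oxygen cannot add across C7=C8 during iodination, and the Si–O link is hydrolysed on work-up.

Step 28
Reactants: 40 (Z)-vinyl iodide
Product: 41 spiro cyclohexene (C3–C11′ bond; C11′ S; C2=C3; C4–OTBS)
Conditions: LiN(SiMe3)2 (2.2 equiv), Pd2(dba)3 (5 mol%), t-Bu3P·HBF4 (12 mol%), toluene–THF, 60 °C
Reagents that add atoms: none
Why: Palladium-catalysed intramolecular α-alkenylation of the lactone enolate closes the six-membered ring; the alkenylpalladium should be delivered on the convex face of the cis-fused lactone (syn to H7′), which sets the spiro centre.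

Step 29
Reactants: 41 spiro cyclohexene
Product: 43 C8 ketone (C7 R with H7 β; side chain equatorial), via alkylborane 42 (not isolated)
Conditions: BH3·SMe2, THF, 0 °C → rt; then N-methylmorpholine N-oxide, Pr4N[RuO4] (cat.), 4 Å MS, CH2Cl2, rt; then DBU, rt
Reagents that add atoms: N-methylmorpholine N-oxide, C[N+]1([O-])CCOCC1
Why: Hydroboration puts boron on the less substituted C8 and in-flask oxidation gives the ketone; DBU then equilibrates C7 to the epimer with the side chain equatorial and cis to the C5 ring bond, so the face of borane attack does not matter.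

Step 30
Reactants: 43 C8 ketone
Product: 44 C8 (R) alcohol, cis to the C7 side chain
Conditions: LiBH(s-Bu)3, THF, −78 °C
Reagents that add atoms: none
Why: The bulky hydride should attack anti to the adjacent C7 substituent, giving the cis 1,2-relationship needed for the cis-fused lactone; lactone and ketal are inert at this temperature.

Step 31
Reactants: 44 C8 (R) alcohol
Product: 45 C8,C12-diol
Conditions: HF·pyridine, pyridine, THF, 0 °C
Reagents that add atoms: none
Why: Buffered fluoride cleaves the primary silyl ether selectively over the hindered secondary C4 silyl ether.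

Step 32
Reactants: 45 C8,C12-diol
Product: 46 bis-lactone ketal (ring A cis-lactone closed)
Conditions: TEMPO (cat.), PhI(OAc)2, CH2Cl2, rt
Reagents that add atoms: none
Why: Oxidative lactonisation of the 1,4-diol through the lactol; the primary alcohol is oxidised first and the tertiary C1 hydroxyl is untouched.

**Side chain, methylene, epoxide**

Step 33
Reactants: 46 bis-lactone ketal
Product: 47 C1′ ketone
Conditions: pyridinium p-toluenesulfonate (cat.), acetone–H2O, 50 °C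
Reagents that add atoms: water, O
Why: Mild acetal hydrolysis frees the ring B ketone and leaves the secondary silyl ether and both lactones.

Step 34
Reactants: 47 C1′ ketone
Product: 48 C1′(5′)-enol triflate
Conditions: KN(SiMe3)2 (2.2 equiv), THF, −78 °C; then PhNTf2, −78 °C
Reagents that add atoms: N-phenylbis(trifluoromethanesulfonimide), O=S(=O)(N(c1ccccc1)S(=O)(=O)C(F)(F)F)C(F)(F)F
Why: Kinetic enolisation of the ketone (more acidic than the ring A lactone) toward the unsubstituted C5′ and O-triflation; C4 is still a silyl ether, so no second ketone competes.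

Step 35
Reactants: 36 (R)-(but-3-yn-2-yloxy)(tert-butyl)dimethylsilane
Product: 49 (R,E)-alkenyl pinacol boronate
Conditions: pinacolborane, Cp2Zr(H)Cl (cat.), Et3N (cat.), neat, 60 °C
Reagents that add atoms: pinacolborane, CC1(C)OBOC1(C)C
Why: Zirconium-catalysed syn-hydroboration of the terminal alkyne gives the E alkenylboronate.

Step 36
Reactants: 48 C1′(5′)-enol triflate; 49 (R,E)-alkenyl pinacol boronate
Product: 50 ring B diene (C5′=C1′–C2′=C3′–C4′ with OTBS at C4′)
Conditions: Pd(dppf)Cl2 (5 mol%), K3PO4, THF–H2O, rt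
Reagents that add atoms: none
Why: Suzuki–Miyaura coupling of the alkenyl triflate and alkenylboronate with retention of both alkene geometries.

Step 37
Reactants: 50 ring B diene
Product: 53 α-methylene lactone (C11=C13), via Mannich base 51 (not isolated), via methiodide 52 (not isolated)
Conditions: LiN(i-Pr)2 (2.3 equiv), THF, −78 °C; Me2N=CH2 I, −78 → 0 °C; then MeI, rt; then aq. NaHCO3
Reagents that add atoms: N,N-dimethylmethyleneiminium iodide, C[N+](C)=C.[I-]
Why: Mannich methylenation with Eschenmoser's salt, quaternisation and elimination; only ring A lactone has an α-hydrogen (C11′ is quaternary) and no ketone is present.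

Step 38
Reactants: 53 α-methylene lactone
Product: 54 C4,C4′-diol
Conditions: HF·pyridine, THF–pyridine, 0 °C → rt
Reagents that add atoms: none
Why: Fluoride removes both secondary silyl ethers under conditions mild enough for the α-methylene lactone.

Step 39
Reactants: 54 C4,C4′-diol
Product: 55 bis-enone (C4 and C4′ ketones)
Conditions: Dess–Martin periodinane, NaHCO3, CH2Cl2, 0 °C → rt
Reagents that add atoms: none
Why: Both secondary allylic alcohols are oxidised; the tertiary C1 hydroxyl cannot react.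

Step 40
Reactants: 55 bis-enone
Product: 56 CNP0177598.1 (target)
Conditions: dimethyldioxirane, acetone, −20 → 0 °C
Reagents that add atoms: dimethyldioxirane, CC1(C)OO1
Why: Electrophilic epoxidation should pick the γ,δ-alkene C5′=C1′ of the dienone, the only alkene not directly conjugated to a carbonyl, and is expected on the α face cis to the C14′ methyl, as the configuration of the target requires.

**Compound list**

1 | (R)-but-3-yn-2-ol | C[C@@H](O)C#C | starting material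
2 | 2-(2-bromoethyl)-1,3-dioxolane | BrCCC1OCCO1 | starting material
3 | (2R)-6-(1,3-dioxolan-2-yl)hex-3-yn-2-ol | C[C@@H](O)C#CCCC1OCCO1 | intermediate
4 | (2R,3E)-6-(1,3-dioxolan-2-yl)hex-3-en-2-ol | C[C@@H](O)/C=C/CCC1OCCO1 | intermediate
5 | ethyl (3R,4E)-3-[2-(1,3-dioxolan-2-yl)ethyl]hex-4-enoate | CCOC(=O)C[C@@H](CCC1OCCO1)/C=C/C | intermediate
6 | ethyl (3R,4E)-3-(3-oxopropyl)hex-4-enoate | CCOC(=O)C[C@@H](CCC=O)/C=C/C | intermediate
7 | ethyl (3R,6R,7S)-6-hydroxy-7-methyl-3-[(E)-prop-1-enyl]non-8-enoate | C=C[C@H](C)[C@H](O)CC[C@H](CC(=O)OCC)/C=C/C | intermediate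
8 | ethyl [(1R,4S,5R)-5-hydroxy-4-methylcyclohept-2-en-1-yl]acetate | CCOC(=O)C[C@@H]1C=C[C@H](C)[C@H](O)CC1 | intermediate
9 | [(1R,4S,5R)-5-hydroxy-4-methylcyclohept-2-en-1-yl]acetic acid | OC(=O)C[C@@H]1C=C[C@H](C)[C@H](O)CC1 | intermediate
10 | (3aR,6R,7R,8S,8aS)-6-hydroxy-8-iodo-7-methyloctahydro-2H-cyclohepta[b]furan-2-one | O=C1O[C@@H]2[C@@H](I)[C@H](C)[C@H](O)CC[C@@H]2C1 | intermediate
11 | (3aR,6R,7S,8aR)-6-hydroxy-7-methyloctahydro-2H-cyclohepta[b]furan-2-one | O=C1O[C@@H]2C[C@H](C)[C@H](O)CC[C@@H]2C1 | intermediate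
12 | (3aR,7S,8aR)-7-methylhexahydro-2H-cyclohepta[b]furan-2,6(3H)-dione | O=C1O[C@@H]2C[C@H](C)C(=O)CC[C@@H]2C1 | intermediate
13 | ring B lactone: 6,6-ethylenedioxy ketal of 12 | O=C1O[C@@H]2C[C@H](C)C3(OCCO3)CC[C@@H]2C1 | intermediate
14 | triethyl phosphonoacetate | CCOC(=O)CP(=O)(OCC)OCC | starting material
15 | (2-bromoethoxy)(tert-butyl)dimethylsilane | BrCCO[Si](C)(C)C(C)(C)C | starting material
16 | ethyl 4-(TBS-oxy)-2-(diethoxyphosphoryl)butanoate (racemic) | CCOC(=O)C(CCO[Si](C)(C)C(C)(C)C)P(=O)(OCC)OCC | intermediate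
17 | 2-(PMB-oxy)acetaldehyde | O=CCOCc1ccc(OC)cc1 | starting material
18 | ethyl (2E)-2-[2-(TBS-oxy)ethyl]-4-(PMB-oxy)but-2-enoate | CCOC(=O)/C(CCO[Si](C)(C)C(C)(C)C)=C/COCc1ccc(OC)cc1 | intermediate
19 | (2E)-2-[2-(TBS-oxy)ethyl]-4-(PMB-oxy)but-2-en-1-ol | OC/C(CCO[Si](C)(C)C(C)(C)C)=C/COCc1ccc(OC)cc1 | intermediate
20 | (2E)-1-bromo-2-[2-(TBS-oxy)ethyl]-4-(PMB-oxy)but-2-ene | BrC/C(CCO[Si](C)(C)C(C)(C)C)=C/COCc1ccc(OC)cc1 | intermediate
21 | prop-2-yn-1-ol | OCC#C | starting material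
22 | (5Z)-5-[2-(TBS-oxy)ethyl]-7-(PMB-oxy)hept-5-en-2-yn-1-ol | OCC#CC/C(CCO[Si](C)(C)C(C)(C)C)=C/COCc1ccc(OC)cc1 | intermediate
23 | (2E,5Z)-5-[2-(TBS-oxy)ethyl]-7-(PMB-oxy)hepta-2,5-dien-1-ol | OC/C=C/C/C(CCO[Si](C)(C)C(C)(C)C)=C/COCc1ccc(OC)cc1 | intermediate
24 | [(2R,3R)-3-{(2E)-2-[2-(TBS-oxy)ethyl]-4-(PMB-oxy)but-2-enyl}oxiran-2-yl]methanol | OC[C@H]1O[C@@H]1C/C(CCO[Si](C)(C)C(C)(C)C)=C/COCc1ccc(OC)cc1 | intermediate
25 | (2S,3R,5Z)-5-[2-(TBS-oxy)ethyl]-7-(PMB-oxy)-3-(prop-1-ynyl)hept-5-ene-1,2-diol | OC[C@@H](O)[C@@H](C#CC)C/C(CCO[Si](C)(C)C(C)(C)C)=C/COCc1ccc(OC)cc1 | intermediate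
26 | (2R,4Z)-4-[2-(TBS-oxy)ethyl]-6-(PMB-oxy)-2-(prop-1-ynyl)hex-4-enal | O=C[C@@H](C#CC)C/C(CCO[Si](C)(C)C(C)(C)C)=C/COCc1ccc(OC)cc1 | intermediate
27 | (2R,4Z)-4-[2-(TBS-oxy)ethyl]-6-(PMB-oxy)-2-(prop-1-ynyl)hex-4-en-1-ol | OC[C@@H](C#CC)C/C(CCO[Si](C)(C)C(C)(C)C)=C/COCc1ccc(OC)cc1 | intermediate
28 | trifluoromethanesulfonate of 27 | FC(F)(F)S(=O)(=O)OC[C@@H](C#CC)C/C(CCO[Si](C)(C)C(C)(C)C)=C/COCc1ccc(OC)cc1 | intermediate
29 | alkylated lactone (C11′–C13′ bond; C13′ anti to C6′; C5 R) | CC#C[C@H](C[C@H]4C(=O)O[C@@H]1C[C@H](C)C5(OCCO5)CC[C@@H]14)C/C(CCO[Si](C)(C)C(C)(C)C)=C/COCc1ccc(OC)cc1 | intermediate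
30 | allylic alcohol (29 with C9–OH) | CC#C[C@H](C[C@H]4C(=O)O[C@@H]1C[C@H](C)C5(OCCO5)CC[C@@H]14)C/C(CCO[Si](C)(C)C(C)(C)C)=C/CO | intermediate
31 | (7R,8S)-7,8-epoxy alcohol | CC#C[C@H](C[C@H]4C(=O)O[C@@H]1C[C@H](C)C5(OCCO5)CC[C@@H]14)C[C@]1(CCO[Si](C)(C)C(C)(C)C)O[C@H]1CO | intermediate
32 | epoxy iodide (C9–I analogue of 31) | CC#C[C@H](C[C@H]4C(=O)O[C@@H]1C[C@H](C)C5(OCCO5)CC[C@@H]14)C[C@]1(CCO[Si](C)(C)C(C)(C)C)O[C@H]1CI | intermediate
33 | key-step precursor: C7 (R) tertiary vinyl carbinol with C5 (R) propynyl | CC#C[C@H](C[C@H]4C(=O)O[C@@H]1C[C@H](C)C5(OCCO5)CC[C@@H]14)C[C@](O)(C=C)CCO[Si](C)(C)C(C)(C)C | intermediate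
34 | (Z)-2-ethylidene-5-vinyltetrahydrofuran (vinyl trans to the C5 branch) | C/C=C1\O[C@@](C=C)(CCO[Si](C)(C)C(C)(C)C)C[C@H]1C[C@H]4C(=O)O[C@@H]2C[C@H](C)C5(OCCO5)CC[C@@H]24 | intermediate
35 | cis-2,7-disubstituted cyclohept-4-enone (C10 S; C5 R) | C[C@H]1CC=C(CCO[Si](C)(C)C(C)(C)C)C[C@@H](C[C@H]4C(=O)O[C@@H]2C[C@H](C)C5(OCCO5)CC[C@@H]24)C1=O | intermediate
36 | (R)-(but-3-yn-2-yloxy)(tert-butyl)dimethylsilane | C[C@@H](O[Si](C)(C)C(C)(C)C)C#C | intermediate
37 | C1 (S) tertiary propargylic alcohol | C[C@H]1CC=C(CCO[Si](C)(C)C(C)(C)C)C[C@@H](C[C@H]4C(=O)O[C@@H]2C[C@H](C)C5(OCCO5)CC[C@@H]24)[C@]1(O)C#C[C@@H](C)O[Si](C)(C)C(C)(C)C | intermediate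
38 | dimethylsilyl (Si–H) ether of 37 | C[C@H]1CC=C(CCO[Si](C)(C)C(C)(C)C)C[C@@H](C[C@H]4C(=O)O[C@@H]2C[C@H](C)C5(OCCO5)CC[C@@H]24)[C@]1(O[SiH](C)C)C#C[C@@H](C)O[Si](C)(C)C(C)(C)C | intermediate
39 | 2,5-dihydro-1,2-oxasilole (Si on C3) | C[C@H]1CC=C(CCO[Si](C)(C)C(C)(C)C)C[C@@H](C[C@H]4C(=O)O[C@@H]2C[C@H](C)C5(OCCO5)CC[C@@H]24)[C@@]16O[Si](C)(C)C(=C6)[C@@H](C)O[Si](C)(C)C(C)(C)C | intermediate
40 | (Z)-vinyl iodide (C3–I) | C[C@H]1CC=C(CCO[Si](C)(C)C(C)(C)C)C[C@@H](C[C@H]4C(=O)O[C@@H]2C[C@H](C)C5(OCCO5)CC[C@@H]24)[C@]1(O)/C=C(\I)[C@@H](C)O[Si](C)(C)C(C)(C)C | intermediate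
41 | spiro cyclohexene (C11′ S) | CC(C)(C)[Si](C)(C)OCCC1=CC[C@H](C)[C@@]3(O)C=C([C@@H](C)O[Si](C)(C)C(C)(C)C)[C@@]4(C[C@@H]3C1)C(=O)O[C@@H]1C[C@H](C)C5(OCCO5)CC[C@@H]14 | intermediate
42 | C8 alkylborane (C7/C8 mixture) | CC(C)(C)[Si](C)(C)OCCC1C(B)C[C@H](C)[C@@]3(O)C=C([C@@H](C)O[Si](C)(C)C(C)(C)C)[C@@]4(C[C@@H]3C1)C(=O)O[C@@H]1C[C@H](C)C5(OCCO5)CC[C@@H]14 | intermediate
43 | C8 ketone (C7 R) | CC(C)(C)[Si](C)(C)OCC[C@@H]1C(=O)C[C@H](C)[C@@]3(O)C=C([C@@H](C)O[Si](C)(C)C(C)(C)C)[C@@]4(C[C@@H]3C1)C(=O)O[C@@H]1C[C@H](C)C5(OCCO5)CC[C@@H]14 | intermediate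
44 | C8 (R) alcohol | CC(C)(C)[Si](C)(C)OCC[C@@H]1[C@H](O)C[C@H](C)[C@@]3(O)C=C([C@@H](C)O[Si](C)(C)C(C)(C)C)[C@@]4(C[C@@H]3C1)C(=O)O[C@@H]1C[C@H](C)C5(OCCO5)CC[C@@H]14 | intermediate
45 | C8,C12-diol | OCC[C@@H]1[C@H](O)C[C@H](C)[C@@]3(O)C=C([C@@H](C)O[Si](C)(C)C(C)(C)C)[C@@]4(C[C@@H]3C1)C(=O)O[C@@H]1C[C@H](C)C5(OCCO5)CC[C@@H]14 | intermediate
46 | bis-lactone ketal | C1C(=O)O[C@@H]2C[C@H](C)[C@@]3(O)C=C([C@@H](C)O[Si](C)(C)C(C)(C)C)[C@@]4(C[C@@H]3C[C@H]12)C(=O)O[C@@H]1C[C@H](C)C5(OCCO5)CC[C@@H]14 | intermediate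
47 | C1′ ketone | C1C(=O)O[C@@H]2C[C@H](C)[C@@]3(O)C=C([C@@H](C)O[Si](C)(C)C(C)(C)C)[C@@]4(C[C@@H]3C[C@H]12)C(=O)O[C@@H]1C[C@H](C)C(=O)CC[C@@H]14 | intermediate
48 | C1′(5′)-enol triflate | C1C(=O)O[C@@H]2C[C@H](C)[C@@]3(O)C=C([C@@H](C)O[Si](C)(C)C(C)(C)C)[C@@]4(C[C@@H]3C[C@H]12)C(=O)O[C@@H]1C[C@H](C)C(OS(=O)(=O)C(F)(F)F)=CC[C@@H]14 | intermediate
49 | (R,E)-2-[3-(TBS-oxy)but-1-enyl]-4,4,5,5-tetramethyl-1,3,2-dioxaborolane | CC1(C)OB(/C=C/[C@@H](C)O[Si](C)(C)C(C)(C)C)OC1(C)C | intermediate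
50 | ring B diene | C1C(=O)O[C@@H]2C[C@H](C)[C@@]3(O)C=C([C@@H](C)O[Si](C)(C)C(C)(C)C)[C@@]4(C[C@@H]3C[C@H]12)C(=O)O[C@@H]1C[C@H](C)C(/C=C/[C@@H](C)O[Si](C)(C)C(C)(C)C)=CC[C@@H]14 | intermediate
51 | C11 dimethylaminomethyl lactone (Mannich base; C11 epimers) | CN(C)CC1C(=O)O[C@@H]2C[C@H](C)[C@@]3(O)C=C([C@@H](C)O[Si](C)(C)C(C)(C)C)[C@@]4(C[C@@H]3C[C@H]12)C(=O)O[C@@H]1C[C@H](C)C(/C=C/[C@@H](C)O[Si](C)(C)C(C)(C)C)=CC[C@@H]14 | intermediate
52 | trimethylammonium iodide of 51 | C[N+](C)(C)CC1C(=O)O[C@@H]2C[C@H](C)[C@@]3(O)C=C([C@@H](C)O[Si](C)(C)C(C)(C)C)[C@@]4(C[C@@H]3C[C@H]12)C(=O)O[C@@H]1C[C@H](C)C(/C=C/[C@@H](C)O[Si](C)(C)C(C)(C)C)=CC[C@@H]14.[I-] | intermediate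
53 | α-methylene lactone (bis-silyl ether) | C=C1C(=O)O[C@@H]2C[C@H](C)[C@@]3(O)C=C([C@@H](C)O[Si](C)(C)C(C)(C)C)[C@@]4(C[C@@H]3C[C@H]12)C(=O)O[C@@H]1C[C@H](C)C(/C=C/[C@@H](C)O[Si](C)(C)C(C)(C)C)=CC[C@@H]14 | intermediate
54 | C4,C4′-diol | C=C1C(=O)O[C@@H]2C[C@H](C)[C@@]3(O)C=C([C@@H](C)O)[C@@]4(C[C@@H]3C[C@H]12)C(=O)O[C@@H]1C[C@H](C)C(/C=C/[C@@H](C)O)=CC[C@@H]14 | intermediate
55 | bis-enone (1′,5′-deoxy target) | C=C1C(=O)O[C@@H]2C[C@H](C)[C@@]3(O)C=C(C(C)=O)[C@@]4(C[C@@H]3C[C@H]12)C(=O)O[C@@H]1C[C@H](C)C(/C=C/C(C)=O)=CC[C@@H]14 | intermediate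
56 | CNP0177598.1 | C=C1C(=O)O[C@@H]2C[C@H](C)[C@@]3(O)C=C(C(C)=O)[C@@]4(C[C@@H]3C[C@H]12)C(=O)O[C@@H]1C[C@H](C)[C@]2(/C=C/C(C)=O)O[C@@H]2C[C@@H]14 | target

**Count and risks**

Total steps: 40. Longest linear sequence: 29 steps (14 → 56 through steps 10–23, 25–34 and 36–40; the branch from 1 through steps 1–9 is equally long).

Steps most likely to fail:

1. Step 28. The hindered lactone enolate may not couple: closure at the quaternary spiro centre could be slow, and the alkenylpalladium could be protonated or reduced instead. Fallback by ring-closing metathesis, from ketone 35 back to spirocycle 41. Vinylmagnesium bromide with CeCl3 would add to C1 to give the vinyl carbinol F6. Double deprotonation with LiN(i-Pr)2 and C-acylation of the lactone enolate on its convex face with (R)-2-(TBS-oxy)propanoyl chloride would give the β-keto lactone F7. Methylenation of the new ketone with Ph3P=CH2 would give the 1,1-disubstituted alkene F8. The second-generation Hoveyda–Grubbs catalyst in hot toluene would then close C2=C3 and deliver 41.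

2. Step 25. Facial selectivity at C1 is uncertain: a slim acetylide may prefer the axial path and give the C1 epimer, which would lead to a cis ring fusion. Fallback with a bulky nucleophile, from 35 back to 37. 2-Lithio-1,3-dithiane, which favours equatorial C–C bond formation, would give the dithiane carbinol F1. MeI and CaCO3 in aqueous MeCN would unmask the α-hydroxy aldehyde F2, and the Ohira–Bestmann reagent with K2CO3 in MeOH would give the ethynyl carbinol F3. Acetyl chloride with PdCl2(PPh3)2, CuI and Et3N would give the ynone F4. Transfer hydrogenation with RuCl[(R,R)-TsDPEN](p-cymene) in i-PrOH, the catalyst antipode being chosen for the (R)-carbinol, would give the diol F5. t-BuMe2SiCl and imidazole would silylate the secondary hydroxyl only and return 37.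

3. Step 40. Facial selectivity of the last oxidation is uncertain: the dioxirane may approach the β face, trans to the C14′ methyl, and give the epimeric epoxide. Fallback by halohydrin inversion, from 55 back to 56. N-Bromosuccinimide in aqueous THF would form the bromonium ion on that same β face and water would open it anti at C1′, giving the bromohydrin F9 (C1′–OH α, C5′–Br β). Ag2O in moist ether would then displace bromide with inversion and give the α-epoxide 56.

**Further compounds**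

F6 | step 28 | C1 vinyl carbinol from 35 | C[C@H]1CC=C(CCO[Si](C)(C)C(C)(C)C)C[C@@H](C[C@H]4C(=O)O[C@@H]2C[C@H](C)C5(OCCO5)CC[C@@H]24)[C@]1(O)C=C
F7 | step 28 | C11′-acylated β-keto lactone | C[C@H]1CC=C(CCO[Si](C)(C)C(C)(C)C)C[C@@H](C[C@]4(C(=O)[C@@H](C)O[Si](C)(C)C(C)(C)C)C(=O)O[C@@H]2C[C@H](C)C5(OCCO5)CC[C@@H]24)[C@]1(O)C=C
F8 | step 28 | metathesis diene (C3=CH2) | C[C@H]1CC=C(CCO[Si](C)(C)C(C)(C)C)C[C@@H](C[C@]4(C(=C)[C@@H](C)O[Si](C)(C)C(C)(C)C)C(=O)O[C@@H]2C[C@H](C)C5(OCCO5)CC[C@@H]24)[C@]1(O)C=C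
F1 | step 25 | C1 (1,3-dithian-2-yl) carbinol | C[C@H]1CC=C(CCO[Si](C)(C)C(C)(C)C)C[C@@H](C[C@H]4C(=O)O[C@@H]2C[C@H](C)C5(OCCO5)CC[C@@H]24)[C@]1(O)C6SCCCS6
F2 | step 25 | C1 α-hydroxy aldehyde | C[C@H]1CC=C(CCO[Si](C)(C)C(C)(C)C)C[C@@H](C[C@H]4C(=O)O[C@@H]2C[C@H](C)C5(OCCO5)CC[C@@H]24)[C@]1(O)C=O
F3 | step 25 | C1 ethynyl carbinol | C[C@H]1CC=C(CCO[Si](C)(C)C(C)(C)C)C[C@@H](C[C@H]4C(=O)O[C@@H]2C[C@H](C)C5(OCCO5)CC[C@@H]24)[C@]1(O)C#C
F4 | step 25 | ynone (C4 ketone) | C[C@H]1CC=C(CCO[Si](C)(C)C(C)(C)C)C[C@@H](C[C@H]4C(=O)O[C@@H]2C[C@H](C)C5(OCCO5)CC[C@@H]24)[C@]1(O)C#CC(C)=O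
F5 | step 25 | C1,C4-diol (C4 R) | C[C@H]1CC=C(CCO[Si](C)(C)C(C)(C)C)C[C@@H](C[C@H]4C(=O)O[C@@H]2C[C@H](C)C5(OCCO5)CC[C@@H]24)[C@]1(O)C#C[C@@H](C)O
F9 | step 40 | bromohydrin (C1′–OH α; C5′–Br β) | C=C1C(=O)O[C@@H]2C[C@H](C)[C@@]3(O)C=C(C(C)=O)[C@@]4(C[C@@H]3C[C@H]12)C(=O)O[C@@H]1C[C@H](C)[C@@](O)(/C=C/C(C)=O)[C@@H](Br)C[C@@H]14
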